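## The problem

Atom numbers follow the ent-kaurane skeleton: ring A is C1–C5 and C10, C19 and the methyl sit on C4, C6 on C5, C20 on C10, ring C is C8, C9, C11–C14, and C15–C16(=C17) is the bridge of ring D. The target is a 6,7-seco-ent-kaurane of the spirolactone type. Quaternary C10 of ring A is the spiro atom of a δ-lactone (C7–O–C20), this lactone is fused through C8–C9 to ring C, and rings C and D form a bicyclo[3.2.1]octane bridged between C8 and C13. Seven stereocentres must be set (C1, C4, C5, C10, C8, C9, C13), three of them quaternary (C4, C8, C10), and the two halves meet at the congested C9–C10 bond. Within ring A the three oxygen-bearing groups (C1–O, C6, C19) lie on one face, so C4 and C5 can steer C1 and C10. No ring spans C9–C10, so C9 needs its own control element, and C8 must carry C7 cis to C10 on ring C. The ring D α-methylene ketone is a Michael acceptor, the acetates and the lactone are base-labile, and the C6 hydroxyl must end free beside two acylated ones. The enone therefore comes last and three kinds of oxygen protection are needed. The enabling feature is that quaternary C8 is α to the C7 carboxyl while C14 lies two atoms from C12. A δ-lactone closed from C7 onto an oxygen at C12, with C13=C14 as a vinyl group on C12, is a Claisen substrate whose [3,3] shift forms C8–C14, closes ring C and passes the C12 configuration on to C8.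

## Retrosynthesis

**Enone and C6 hydroxyl last.** Target 36 is traced to its 4-methoxybenzyl ether 35, to the allylic alcohol 34 and to the 15-deoxo alkene 33. The cuts are the C15 oxygen and the O–benzyl bond. C15 is the only allylic position that can be oxidised, since C13 is a bridgehead. Keeping the Michael acceptor out of every earlier step is worth the two late oxidations. The forward steps must leave acetates and lactone alone.

**Acetates from silyl ethers.** 33 comes from diol 32 and the bis-silyl ether 31. Acetates could not pass the strongly basic steps, so C1 and C19 travel as tert-butyldimethylsilyl ethers. C6 carries a different group so that it alone ends free.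

**Ring D by the C13–C16 bond.** 31 is cut at C13–C16 to the alkynyl spirolactone 29. The alternative cut C8–C15 would mean alkylating a ring-fusion carbon of a bicycle. The alkene left by the Claisen step (C12=C13) is exactly where a C16 vinyl radical needs it. The forward step must close 5-exo and must not rearrange.

**Lactone C7–O–C20.** 29 opens to acid 27, and so to 26. Only the C20 oxygen may be free at this point, because the C1 oxygen could close an isomeric six-membered lactone. C20 therefore carries a triethylsilyl ether, which is removed beside the hindered tert-butyldimethylsilyl ethers.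

**Key cut, C8–C14 with O–C12 restored.** Acid 26 is traced to the 6-vinyl δ-lactone 23. Quaternary C8 becomes a lactone α-carbon, ring C disappears, and the C8 configuration is traded for a carbinol centre at C12. A Diels–Alder route to ring C, or alkylation of a ring C enolate, would have nothing comparable to fix C8 against C9. The forward step needs the 4,6-trans relation of ring A (on C9) and vinyl (on C12), and enolisation at a hindered carbon.

**C8–C15.** 23 comes from lactone 21 and bromide 22 by enolate alkylation. The C8 configuration is erased in the next step, so no selectivity is asked.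

**C9–C10.** 21, via alcohol 20, is cut between the two halves into spiro-epoxide 14 and unsaturated lactone 19. A polar union through a C10 enolate would risk β-elimination of the C1 oxygen and would bring C20 at the acid level, which could not be reduced beside the lactone. A C10 radical from the epoxide tolerates the β-oxygen and delivers C20 as the free alcohol. The forward step must add to the ring A face opposite C1–O, C6 and C19, and trans to the vinyl group of 19.

**Lactone 19.** 19 comes from acrylate 18 by ring-closing metathesis (C8=C9). 18 comes from dienol 16 and acid chloride 17. 16 comes from aldehyde 15 by asymmetric allylation, which sets C12.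

**Epoxide 14.** 14 is traced to alkene 13, diol 12 and keto aldehyde 11. C20 enters as a methylidene group on C10, and C1 is set by hydride delivery opposite C6 and C19. 11 comes from the silyl enol ether 8, whose double bond points only towards C10.

**Ring A by cycloaddition.** 8 is cut at C2–C3 and C4–C5 into diene 6 and aldehyde 7. One step makes quaternary C4 and C5 with the formyl group (C19) cis to C6. It also yields a single enol ether regioisomer, which a ketone alkylation route could not guarantee. The forward step must be endo-selective and face-selective.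

**Diene 6.** 6 comes from enone 5 by enol silylation. 5 comes from allyl ether 3 and ketone 4 by cross-metathesis. 3 comes from alcohol 1 and bromide 2.

## Roads not taken

**Alternative 1:** The cut is at C10–C20 and C5–C6. The ring A cyclohexenone A1, with the C9 side chain attached, would be irradiated with vinylene carbonate A2 to give the cyclobutane carbonate A3. Hydrolysis and glycol cleavage would later free C6 and C20 as aldehydes.
- Merits: one step makes quaternary C10 and C5 with C6 and C20 cis, from a flat enone. No hindered intermolecular C–C coupling is needed, and the C1 oxygen is present as the ketone.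
- Weak points: C20 must end cis to C19, so the cycloaddition has to occur on the enone face next to the CH2O group of quaternary C4, which is the more hindered face. C9 is an open-chain centre with nothing in the photoreaction to relate it to C10. After cleavage the C20 aldehyde sits on a quaternary carbon α to the C1 ketone, where it is prone to retro-Claisen loss, and it must be told apart from the C6 aldehyde. Rings C and D and quaternary C8 are untouched.
- Comparison: for ring A alone this road is shorter than steps 1–8 and 12, and it answers the C9–C10 congestion better. The chosen plan forms C10 on the face opposite all three oxygenated substituents, differentiates C6 from C20 from the start, and gains the C12 control element for C8 in the same coupling.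

**Alternative 2:** The cut is at C13–C14 and C8–C15. A zerovalent palladium catalyst would release a trimethylenemethane dipole from the silylmethyl allyl acetate at the end of the C9 side chain of the α-methylene spirolactone A4. Attack of C13 on C14 would close ring C, and collapse of the C8 enolate onto C15 would close ring D, giving the 15-deoxo tetracycle A5.
- Merits: two rings, quaternary C8 and C13 arise in one late step with lactone and acetates in place. For rings C and D this is clearly shorter than steps 14–18.
- Weak points: the tether joins the dipole to the α-carbon of the acceptor, so the adduct must be bridged. Intramolecular cycloadditions of this kind have far less precedent in the bridged mode than in the fused mode. The first bond is a 6-endo Michael addition by the substituted terminus and the second must form a quaternary centre. C8 and C13 depend on the conformation of a flexible chain next to C9. Protodesilylation and elimination compete.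
- Comparison: this road is bolder and shorter. The chosen plan offers transfer of chirality to C8 through a rigid bicyclic transition state, and closer precedent for its ring-forming steps.

**Alternative 3:** The cut is at C9–C10 and O–C7. The trivalent titanium reagent of step 12 would open the ring A spiro-epoxide A6 to the C10 radical, which would add to 2,2,2-trifluoroethyl acrylate A7. The C20 alkoxide would then close onto the ester to give the saturated spirolactone A8.
- Merits: the radical meets an unhindered acrylate, and quaternary C10 and the C7–O–C20 lactone form together. As a coupling it is more reliable than step 12, which uses a β-substituted acceptor.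
- Weak points: C8 and C9 arrive as methylene groups. The C9 stereocentre, quaternary C8 and C13 must then all be built on the spirolactone by desaturation and further C–C bond formation, with only remote control from ring A.
- Comparison: the chosen plan asks more of the same radical. In return C9 is set in the coupling, and the acceptor brings C11–C14 and the C12 stereocentre, so rings C and D follow in five steps.

Key step: step 15

Assumption: the antipode of the oxazaborolidinium catalyst in step 4 is chosen from its accepted model for 2-substituted acroleins; if 8 formed as its mirror image, the mirror-image catalyst would be used.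
Remark: C10 in 9, 10 and 14, C8 in 23, C15 in 34 and the alkene geometry of 30 are erased later; one isomer is named and drawn (30 without geometry).

## Route

Step 1
Reactants: 1 4-methoxybenzyl alcohol; 2 3-bromoprop-1-ene
Product: 3 1-methoxy-4-[(prop-2-en-1-yloxy)methyl]benzene
Conditions: NaH, THF/DMF, 0 → 23 °C
Reagents that add atoms: none
Why: Williamson ether synthesis of a primary alkoxide with an allylic bromide; it brings the C6 oxygen under the one group that can be removed last, oxidatively, beside acetates and an enone.

Step 2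
Reactants: 3 1-methoxy-4-[(prop-2-en-1-yloxy)methyl]benzene; 4 but-3-en-2-one
Product: 5 (3E)-5-[(4-methoxybenzyl)oxy]pent-3-en-2-one
Conditions: second-generation Hoveyda–Grubbs catalyst (2 mol %), CH2Cl2, 40 °C
Reagents that add atoms: none
Why: Olefin cross-metathesis of a terminal allyl ether with an electron-poor vinyl ketone (in excess) favours the cross product and the E-enone.

Step 3
Reactants: 5 (3E)-5-[(4-methoxybenzyl)oxy]pent-3-en-2-one
Product: 6 {[(3E)-5-[(4-methoxybenzyl)oxy]penta-1,3-dien-2-yl]oxy}tri(propan-2-yl)silane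
Conditions: iPr3SiOTf, Et3N, CH2Cl2, 0 °C
Reagents that add atoms: triisopropylsilyl trifluoromethanesulfonate, CC(C)[Si](C(C)C)(C(C)C)OS(=O)(=O)C(F)(F)F
Why: Soft enolisation at the α′-methyl group gives the cross-conjugated 2-silyloxy diene with the E double bond untouched; the bulky silyl group keeps the diene and its adduct stable to the acidic catalyst of step 4.

Step 4
Reactants: 6 {[(3E)-5-[(4-methoxybenzyl)oxy]penta-1,3-dien-2-yl]oxy}tri(propan-2-yl)silane; 7 2-methylprop-2-enal
Product: 8 (1R,2S)-2-{[(4-methoxybenzyl)oxy]methyl}-1-methyl-4-[(triisopropylsilyl)oxy]cyclohex-3-ene-1-carbaldehyde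
Conditions: oxazaborolidinium triflimide from (R)-diphenylprolinol and o-tolylboronic acid (20 mol %), CH2Cl2, −78 °C
Reagents that add atoms: none
Why: Diels–Alder cycloaddition under chiral oxazaborolidinium catalysis, a known pairing of 2-silyloxy dienes with 2-substituted acroleins. The silyloxy group ("para") and the C5 substituent ("ortho") both direct C2 to C3 and C5 to C4; the endo transition state puts formyl (C19) cis to C6, and the catalyst face sets C4 and C5 absolutely. The enol ether double bond can only lie between C1 and C10.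

Step 5
Reactants: 8 (1R,2S)-2-{[(4-methoxybenzyl)oxy]methyl}-1-methyl-4-[(triisopropylsilyl)oxy]cyclohex-3-ene-1-carbaldehyde
Product: 11 (1R,2R)-2-{[(4-methoxybenzyl)oxy]methyl}-1-methyl-3-methylidene-4-oxocyclohexane-1-carbaldehyde, via Mannich base 9 (not isolated), via ammonium iodide 10 (not isolated)
Conditions: Me2N=CH2 I, CH2Cl2, 23 °C; MeI; aq. NaHCO3
Reagents that add atoms: dimethyl(methylidene)ammonium iodide, C=[N+](C)C.[I-]
Why: Mannich aminomethylation of the silyl enol ether occurs at C10, the only enol carbon; N-methylation and E1cB loss of trimethylamine give the exocyclic enone with C20 in place. The aldehyde has no α-hydrogen and stays inert.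

Step 6
Reactants: 11 (1R,2R)-2-{[(4-methoxybenzyl)oxy]methyl}-1-methyl-3-methylidene-4-oxocyclohexane-1-carbaldehyde
Product: 12 (1S,3R,4R)-4-(hydroxymethyl)-3-{[(4-methoxybenzyl)oxy]methyl}-4-methyl-2-methylidenecyclohexan-1-ol
Conditions: NaBH4 (excess), CeCl3·7H2O, MeOH, −78 → 0 °C
Reagents that add atoms: none
Why: Luche reduction gives 1,2-delivery to the enone and reduces the neopentyl aldehyde in the same operation. Hydride should reach C1 from the face opposite C6 and C19, which places the C1 hydroxyl cis to both, as in the target.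

Step 7
Reactants: 12 (1S,3R,4R)-4-(hydroxymethyl)-3-{[(4-methoxybenzyl)oxy]methyl}-4-methyl-2-methylidenecyclohexan-1-ol
Product: 13 bis(tert-butyldimethylsilyl) ether of 12 (C1 and C19 oxygens)
Conditions: tBuMe2SiOTf, 2,6-lutidine, CH2Cl2, −78 → 0 °C
Reagents that add atoms: tert-butyldimethylsilyl trifluoromethanesulfonate, CC(C)(C)[Si](C)(C)OS(=O)(=O)C(F)(F)F
Why: Silyl triflate silylation also reaches the neopentyl C19 oxygen; these ethers withstand the amide bases of steps 14 and 15, where acetates would not.

Step 8
Reactants: 13 bis(tert-butyldimethylsilyl) ether of 12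
Product: 14 (3R,4S,5R,8S)-8-[(tert-butyldimethylsilyl)oxy]-5-{[(tert-butyldimethylsilyl)oxy]methyl}-4-{[(4-methoxybenzyl)oxy]methyl}-5-methyl-1-oxaspiro[2.5]octane
Conditions: mCPBA, NaHCO3, CH2Cl2, 0 °C
Reagents that add atoms: 3-chloroperoxybenzoic acid, OOC(=O)c1cccc(Cl)c1
Why: Prilezhaev epoxidation of the only alkene; the C10 configuration is irrelevant because step 12 makes C10 a planar radical.

Step 9
Reactants: 15 prop-2-enal
Product: 16 (3S)-hexa-1,5-dien-3-ol
Conditions: (−)-Ipc2BOMe, allylMgBr, Et2O, −78 → 23 °C; 15, −78 °C; NaOH, H2O2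
Reagents that add atoms: allylmagnesium bromide, C=CC[Mg]Br
Why: Brown allylboration through a closed chair transition state; the isopinocampheyl groups from (+)-α-pinene should deliver allyl to the aldehyde face that gives the S carbinol, the future C12.

Step 10
Reactants: 16 (3S)-hexa-1,5-dien-3-ol; 17 prop-2-enoyl chloride
Product: 18 (3S)-hexa-1,5-dien-3-yl prop-2-enoate
Conditions: Et3N, DMAP (cat.), CH2Cl2, 0 °C
Reagents that add atoms: none
Why: O-acylation of the secondary alcohol by the acid chloride under amine base; the stereocentre is not involved.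

Step 11
Reactants: 18 (3S)-hexa-1,5-dien-3-yl prop-2-enoate
Product: 19 (6S)-6-ethenyl-5,6-dihydro-2H-pyran-2-one
Conditions: second-generation Grubbs catalyst (5 mol %), CH2Cl2 (0.005 M), 40 °C
Reagents that add atoms: none
Why: Ring-closing metathesis starts at the unhindered allyl terminus and closes onto the acrylate to the six-membered lactone (C8=C9); closure onto the carbinol vinyl group to a butenolide is much slower, so that group survives as C13=C14.

Step 12
Reactants: 14 ring A spiro-epoxide; 19 (6S)-6-ethenyl-5,6-dihydro-2H-pyran-2-one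
Product: 20 (4R,6S)-6-ethenyl-4-[ring A]oxan-2-one with free C20 hydroxyl (ring A 1S,4R,5R,10S)
Conditions: Cp2TiCl2 (2.5 equiv), Zn, THF, 23 °C; slow addition of 14 to Cp2TiCl and 19 (3 equiv); aq. NaH2PO4
Reagents that add atoms: none
Why: Proposed new method: Cp2TiCl (trivalent titanium) opens the epoxide at the more substituted C–O bond to the tertiary C10 radical carrying the C20 titanium alkoxide; this nucleophilic radical adds to C9 of 19 and a second Cp2TiCl reduces the α-carbonyl radical to a titanium enolate that is protonated on work-up. The closest known reaction type is the reductive epoxide–acrylate coupling with Cp2TiCl (Nugent–RajanBabu conditions), established for spiro-epoxides and acrylates but not for an endocyclic β-substituted δ-lactone acceptor. C10 should be set by approach to the ring A face opposite C1–O, C6 and C19, and C9 by axial attack trans to the C12 vinyl group.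

Step 13
Reactants: 20 hydroxy lactone
Product: 21 C20 triethylsilyl ether of 20
Conditions: Et3SiCl, imidazole, CH2Cl2, 0 °C
Reagents that add atoms: chlorotriethylsilane, CC[Si](Cl)(CC)CC
Why: Silylation of the primary neopentyl alcohol; the triethylsilyl ether can later be removed beside the two hindered tert-butyldimethylsilyl ethers, and prompt protection prevents migration of the lactone from O–C12 to O–C20.

Step 14
Reactants: 21 C20 triethylsilyl ether of 20; 22 3-bromo-1-(trimethylsilyl)prop-1-yne
Product: 23 (3S,4R,6S)-6-ethenyl-4-[ring A]-3-[3-(trimethylsilyl)prop-2-yn-1-yl]oxan-2-one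
Conditions: LiN(iPr)2, THF, −78 °C; 22, DMPU, −78 → −30 °C
Reagents that add atoms: none
Why: Alkylation of the lithium lactone enolate by a propargylic bromide forms C8–C15; entry trans to ring A is expected, but the C8 configuration is erased in step 15.

Step 15
Reactants: 23 (3S,4R,6S)-6-ethenyl-4-[ring A]-3-[3-(trimethylsilyl)prop-2-yn-1-yl]oxan-2-one
Product: 26 ring C cyclohexene acid (8R,9S,10S) bearing the silylpropargyl group on C8, via silyl ketene acetal 24 (not isolated), via trimethylsilyl ester 25 (not isolated)
Conditions: LiN(iPr)2, Me3SiCl/Et3N, THF, −78 → 23 °C; PhMe, 110 °C; aq. citric acid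
Reagents that add atoms: none
Why: LiN(iPr)2 removes the C8 hydrogen and Me3SiCl traps the enolate on oxygen; the geometry of ketene acetal 24 is fixed because both oxygens lie in the ring. On heating, 24 undergoes a [3,3]-sigmatropic Ireland–Claisen shift through a boat-like transition state shaped like bicyclo[2.2.2]octane, in which C14 reaches C8 while O–C12 breaks; the closest known reaction type is the Claisen ring contraction of 6-alkenyl δ-lactone silyl ketene acetals to cyclohex-3-ene carboxylic acids. Ring C (C8, C14, C13, C12, C11, C9) closes within this pericyclic array, so no exo or endo choice arises and the C12=C13 bond is necessarily cis. Quaternary C8 is set by suprafacial transfer of chirality from C12, since the vinyl group can reach only the face on which C12 holds it. Ring A on C9 is trans to the vinyl group and therefore points away from the incoming C13–C14 bridge, and the product carries C7 cis to C10 on ring C, as the later lactone requires. The step needs complete O-silylation of a hindered, fully substituted enolate; the alkyne is capped by silicon, so C8–H is the only acidic C–H. Both C8 epimers of 23 give the same ketene acetal, and aqueous acid hydrolyses silyl ester 25 to 26.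

Step 16
Reactants: 26 ring C cyclohexene acid
Product: 27 terminal alkyne acid (prop-2-yn-1-yl on C8)
Conditions: K2CO3, MeOH, 23 °C; aq. NaH2PO4
Reagents that add atoms: none
Why: Base-mediated methanolysis of the alkynyl C–Si bond frees the terminal alkyne needed in step 18; partial loss of the triethylsilyl ether would be harmless, because step 17 removes it.

Step 17
Reactants: 27 terminal alkyne acid
Product: 29 alkynyl spirolactone (C7–O–C20), via hydroxy acid 28 (not isolated)
Conditions: PPTS, MeOH/CH2Cl2, 0 °C; then EDCI·HCl, DMAP, CH2Cl2, 23 °C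
Reagents that add atoms: none
Why: Mild acid methanolysis removes the primary triethylsilyl ether while the hindered tert-butyldimethylsilyl ethers stay; carbodiimide activation (Steglich conditions) closes the six-membered lactone. Only C20–OH is free, so the C1 oxygen cannot compete.

Step 18
Reactants: 29 alkynyl spirolactone
Product: 31 16-methylidene bicyclo[3.2.1]octane spirolactone (8R,9S,10S,13R), via vinylstannane 30 (not isolated)
Conditions: nBu3SnH, AIBN, PhH (0.05 M), 80 °C; then SiO2, CH2Cl2, 23 °C
Reagents that add atoms: none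
Why: The stannyl radical adds to alkyne carbon C17, and the C16 vinyl radical closes 5-exo-trig onto C13 on the only face the C8 tether allows, which fixes C13. The C12 radical takes hydrogen from the stannane and silica protodestannylates 30; this enyne radical cyclisation is an established route to kaurane-type bicyclo[3.2.1]octanes.

Step 19
Reactants: 31 16-methylidene bicyclo[3.2.1]octane spirolactone
Product: 32 C1,C19 diol
Conditions: aq. HF (48 %), MeCN, 0 → 23 °C
Reagents that add atoms: none
Why: Fluoride-assisted acidic cleavage of both silyl ethers, including the hindered C1 ether; the benzyl-type ether, the lactone and the exocyclic alkene are stable to these conditions.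

Step 20
Reactants: 32 C1,C19 diol
Product: 33 C1,C19 diacetate
Conditions: Ac2O, DMAP, pyridine, CH2Cl2, 23 °C
Reagents that add atoms: acetic anhydride, CC(=O)OC(C)=O
Why: DMAP-catalysed acylation of the primary and the hindered secondary alcohol; C6 stays masked and therefore differentiated.

Step 21
Reactants: 33 C1,C19 diacetate
Product: 34 15-hydroxy-16-ene (15S drawn)
Conditions: SeO2, tBuOOH, CH2Cl2, 23 °C
Reagents that add atoms: selenium dioxide, O=[Se]=O; tert-butyl hydroperoxide, CC(C)(C)OO
Why: Allylic oxidation by SeO2 (ene reaction, then [2,3]-sigmatropic shift) turned over by the hydroperoxide; C15 is the only allylic position that can react because C13 is a bridgehead, and the C15 configuration is lost in step 22.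

Step 22
Reactants: 34 15-hydroxy-16-ene
Product: 35 15-oxo-16-ene 4-methoxybenzyl ether
Conditions: Dess–Martin periodinane, NaHCO3, CH2Cl2, 0 → 23 °C
Reagents that add atoms: none
Why: Dess–Martin oxidation of the secondary allylic alcohol under buffered, non-nucleophilic conditions gives the α-methylene ketone without conjugate addition or acyl migration.

Step 23
Reactants: 35 15-oxo-16-ene 4-methoxybenzyl ether
Product: 36 CNP0105570.2
Conditions: DDQ, CH2Cl2/pH 7 buffer, 0 → 23 °C
Reagents that add atoms: none
Why: Oxidative cleavage of the 4-methoxybenzyl ether by DDQ (benzylic hydride abstraction, hydrolysis of the hemiacetal) at neutral pH; acetates, lactone and the electron-poor enone are not attacked.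

## Compound list

Abbreviation used in the names of 20–23: "[ring A]" is the ring A unit attached through C10 with the 1S,4R,5R,10S configuration, C1 and C19 as tert-butyldimethylsilyl ethers and C6 as the 4-methoxybenzyl ether.

1 | 4-methoxybenzyl alcohol | COc1ccc(CO)cc1 | starting material
2 | 3-bromoprop-1-ene (allyl bromide) | C=CCBr | starting material
3 | 1-methoxy-4-[(prop-2-en-1-yloxy)methyl]benzene | C=CCOCc1ccc(OC)cc1 | intermediate
4 | but-3-en-2-one | CC(=O)C=C | starting material
5 | (3E)-5-[(4-methoxybenzyl)oxy]pent-3-en-2-one | CC(=O)/C=C/COCc1ccc(OC)cc1 | intermediate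
6 | {[(3E)-5-[(4-methoxybenzyl)oxy]penta-1,3-dien-2-yl]oxy}tri(propan-2-yl)silane | C=C(O[Si](C(C)C)(C(C)C)C(C)C)/C=C/COCc1ccc(OC)cc1 | intermediate
7 | 2-methylprop-2-enal (methacrolein) | CC(=C)C=O | starting material
8 | (1R,2S)-2-{[(4-methoxybenzyl)oxy]methyl}-1-methyl-4-[(triisopropylsilyl)oxy]cyclohex-3-ene-1-carbaldehyde (formyl cis to the ether arm) | C1=C(O[Si](C(C)C)(C(C)C)C(C)C)CC[C@@](C)(C=O)[C@H]1COCc2ccc(OC)cc2 | intermediate
9 | (1R,2S,3R)-3-[(dimethylamino)methyl]-2-{[(4-methoxybenzyl)oxy]methyl}-1-methyl-4-oxocyclohexane-1-carbaldehyde (C3 epimer immaterial) | CN(C)C[C@@H]1C(=O)CC[C@@](C)(C=O)[C@H]1COCc2ccc(OC)cc2 | intermediate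
10 | N-methyl ammonium iodide of 9 | C[N+](C)(C)C[C@@H]1C(=O)CC[C@@](C)(C=O)[C@H]1COCc2ccc(OC)cc2.[I-] | intermediate
11 | (1R,2R)-2-{[(4-methoxybenzyl)oxy]methyl}-1-methyl-3-methylidene-4-oxocyclohexane-1-carbaldehyde | C=C1C(=O)CC[C@@](C)(C=O)[C@H]1COCc2ccc(OC)cc2 | intermediate
12 | (1S,3R,4R)-4-(hydroxymethyl)-3-{[(4-methoxybenzyl)oxy]methyl}-4-methyl-2-methylidenecyclohexan-1-ol | C=C1[C@@H](O)CC[C@@](C)(CO)[C@H]1COCc2ccc(OC)cc2 | intermediate
13 | bis(tert-butyldimethylsilyl) ether of 12 (1S,3R,4R) | C=C1[C@@H](O[Si](C)(C)C(C)(C)C)CC[C@@](C)(CO[Si](C)(C)C(C)(C)C)[C@H]1COCc2ccc(OC)cc2 | intermediate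
14 | (3R,4S,5R,8S)-8-[(tert-butyldimethylsilyl)oxy]-5-{[(tert-butyldimethylsilyl)oxy]methyl}-4-{[(4-methoxybenzyl)oxy]methyl}-5-methyl-1-oxaspiro[2.5]octane (spiro centre immaterial) | O1C[C@]12[C@@H](O[Si](C)(C)C(C)(C)C)CC[C@@](C)(CO[Si](C)(C)C(C)(C)C)[C@H]2COCc3ccc(OC)cc3 | intermediate
15 | prop-2-enal (acrolein) | C=CC=O | starting material
16 | (3S)-hexa-1,5-dien-3-ol | C=C[C@@H](O)CC=C | intermediate
17 | prop-2-enoyl chloride (acryloyl chloride) | C=CC(Cl)=O | starting material
18 | (3S)-hexa-1,5-dien-3-yl prop-2-enoate | C=C[C@@H](OC(=O)C=C)CC=C | intermediate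
19 | (6S)-6-ethenyl-5,6-dihydro-2H-pyran-2-one | C=C[C@@H]1CC=CC(=O)O1 | intermediate
20 | (4R,6S)-6-ethenyl-4-[ring A]oxan-2-one, C20 free hydroxyl (kaurane 9R,12S) | C=C[C@@H]1C[C@@H]([C@]2(CO)[C@@H](O[Si](C)(C)C(C)(C)C)CC[C@@](C)(CO[Si](C)(C)C(C)(C)C)[C@H]2COCc3ccc(OC)cc3)CC(=O)O1 | intermediate
21 | C20 triethylsilyl ether of 20 | C=C[C@@H]1C[C@@H]([C@]2(CO[Si](CC)(CC)CC)[C@@H](O[Si](C)(C)C(C)(C)C)CC[C@@](C)(CO[Si](C)(C)C(C)(C)C)[C@H]2COCc3ccc(OC)cc3)CC(=O)O1 | intermediate
22 | 3-bromo-1-(trimethylsilyl)prop-1-yne | BrCC#C[Si](C)(C)C | starting material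
23 | (3S,4R,6S)-6-ethenyl-4-[ring A, C20 triethylsilyl ether]-3-[3-(trimethylsilyl)prop-2-yn-1-yl]oxan-2-one (4,6-trans; C3 epimer immaterial) | C=C[C@@H]1C[C@@H]([C@]2(CO[Si](CC)(CC)CC)[C@@H](O[Si](C)(C)C(C)(C)C)CC[C@@](C)(CO[Si](C)(C)C(C)(C)C)[C@H]2COCc3ccc(OC)cc3)[C@H](CC#C[Si](C)(C)C)C(=O)O1 | intermediate
24 | cyclic trimethylsilyl ketene acetal of 23 (C8=C7) | C=C[C@@H]1C[C@@H]([C@]2(CO[Si](CC)(CC)CC)[C@@H](O[Si](C)(C)C(C)(C)C)CC[C@@](C)(CO[Si](C)(C)C(C)(C)C)[C@H]2COCc3ccc(OC)cc3)C(CC#C[Si](C)(C)C)=C(O[Si](C)(C)C)O1 | intermediate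
25 | trimethylsilyl ester of 26 | C[Si](C)(C)OC(=O)[C@@]1(CC#C[Si](C)(C)C)CC=CC[C@H]1[C@]2(CO[Si](CC)(CC)CC)[C@@H](O[Si](C)(C)C(C)(C)C)CC[C@@](C)(CO[Si](C)(C)C(C)(C)C)[C@H]2COCc3ccc(OC)cc3 | intermediate
26 | ring C cyclohex-3-ene carboxylic acid (8R,9S,10S): C8 carries CO2H (C7) and the silylpropargyl group, C9 carries ring A with C7 cis to C10 | OC(=O)[C@@]1(CC#C[Si](C)(C)C)CC=CC[C@H]1[C@]2(CO[Si](CC)(CC)CC)[C@@H](O[Si](C)(C)C(C)(C)C)CC[C@@](C)(CO[Si](C)(C)C(C)(C)C)[C@H]2COCc3ccc(OC)cc3 | intermediate
27 | terminal alkyne acid from 26 (8R,9S,10S) | OC(=O)[C@@]1(CC#C)CC=CC[C@H]1[C@]2(CO[Si](CC)(CC)CC)[C@@H](O[Si](C)(C)C(C)(C)C)CC[C@@](C)(CO[Si](C)(C)C(C)(C)C)[C@H]2COCc3ccc(OC)cc3 | intermediate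
28 | C20 hydroxy acid from 27 | OC(=O)[C@@]1(CC#C)CC=CC[C@H]1[C@]2(CO)[C@@H](O[Si](C)(C)C(C)(C)C)CC[C@@](C)(CO[Si](C)(C)C(C)(C)C)[C@H]2COCc3ccc(OC)cc3 | intermediate
29 | alkynyl spirolactone (C7–O–C20; 8R,9S,10S; ring C 12-ene) | O=C1[C@@]2(CC#C)CC=CC[C@H]2[C@]3(CO1)[C@@H](O[Si](C)(C)C(C)(C)C)CC[C@@](C)(CO[Si](C)(C)C(C)(C)C)[C@H]3COCc4ccc(OC)cc4 | intermediate
30 | C17 tributylstannyl derivative of 31 (E/Z mixture) | CCCC[Sn](CCCC)(CCCC)C=C1C[C@]23C[C@H]1CC[C@H]2[C@]1(COC3=O)[C@@H](O[Si](C)(C)C(C)(C)C)CC[C@@](C)(CO[Si](C)(C)C(C)(C)C)[C@H]1COCc1ccc(OC)cc1 | intermediate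
31 | 6,7-seco-ent-kaur-16-en-7,20-olide, C1 and C19 tert-butyldimethylsilyl ethers, C6 4-methoxybenzyl ether (8R,9S,10S,13R) | C=C1C[C@]23C[C@H]1CC[C@H]2[C@]1(COC3=O)[C@@H](O[Si](C)(C)C(C)(C)C)CC[C@@](C)(CO[Si](C)(C)C(C)(C)C)[C@H]1COCc1ccc(OC)cc1 | intermediate
32 | C1,C19 diol from 31 | C=C1C[C@]23C[C@H]1CC[C@H]2[C@]1(COC3=O)[C@@H](O)CC[C@@](C)(CO)[C@H]1COCc1ccc(OC)cc1 | intermediate
33 | C1,C19 diacetate | C=C1C[C@]23C[C@H]1CC[C@H]2[C@]1(COC3=O)[C@@H](OC(C)=O)CC[C@@](C)(COC(C)=O)[C@H]1COCc1ccc(OC)cc1 | intermediate
34 | 15-hydroxy derivative of 33 (15S drawn, hydroxyl on the C14 side; epimer immaterial) | C=C1[C@H](O)[C@]23C[C@H]1CC[C@H]2[C@]1(COC3=O)[C@@H](OC(C)=O)CC[C@@](C)(COC(C)=O)[C@H]1COCc1ccc(OC)cc1 | intermediate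
35 | 15-oxo-16-ene, C6 4-methoxybenzyl ether (1S,4R,5R,8S,9S,10S,13R) | C=C1C(=O)[C@]23C[C@H]1CC[C@H]2[C@]1(COC3=O)[C@@H](OC(C)=O)CC[C@@](C)(COC(C)=O)[C@H]1COCc1ccc(OC)cc1 | intermediate
36 | CNP0105570.2: 1,19-diacetoxy-6-hydroxy-15-oxo-6,7-seco-ent-kaur-16-en-7,20-olide (1S,4R,5R,8S,9S,10S,13R) | C=C1C(=O)[C@]23C[C@H]1CC[C@H]2[C@]1(COC3=O)[C@@H](OC(C)=O)CC[C@@](C)(COC(C)=O)[C@H]1CO | target

## Step count and least certain steps

Total: 23 steps. Longest linear sequence: 20 steps (1–8, then 12–23); the lactone branch (9–11) has 3 steps.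

**Step 12 (proposed new method).** The tertiary C10 radical, flanked by two substituted carbons, may add too slowly to the β-substituted acceptor. Trapping by a second Cp2TiCl, followed by loss of the titanium oxide or of a β-hydrogen, would then win. The lactone may also migrate from O–C12 to the free C20 oxygen before silylation. The fallback uses known chemistry and runs from 13 to 21. Dihydroxylation of 13 (OsO4 cat., N-methylmorpholine N-oxide) gives the diol F1. Et3SiCl and imidazole silylate its primary hydroxyl to give the triethylsilyl ether F2. Methyl chlorooxoacetate with Et3N and DMAP acylates the tertiary hydroxyl to give the methyl oxalate F3, and CsOH hydrolyses this to the cesium oxalate F4. Blue-light irradiation of F4 with [Ir{dF(CF3)ppy}2(dtbbpy)]PF6 and 19 in DME/DMF/H2O releases the same C10 radical by double decarboxylation. Its Giese addition to the cyclic acceptor gives 21 directly, a photoredox coupling of tertiary alkyl oxalates that is known for endocyclic unsaturated lactones and enones.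

**Step 15 (key step).** Deprotonation at C8 may be slow, because in the trans isomer of 23 the C8 hydrogen lies on the face of ring A. The tetrasubstituted ketene acetal may then form incompletely, or C-silylation and lactone condensation may intervene. The boat transition state also has to form a quaternary centre next to C9. The fallback runs from 21 to 26. The unsubstituted lactone 21 is put through the same silylation and heating, by way of the less hindered silyl ketene acetal F5 and the trimethylsilyl ester F6, to give the C8–H acid F7. The dianion of F7 (LiN(iPr)2, 2.2 equiv, THF/DMPU) is then alkylated at C8 with 22 on the face opposite ring A, which gives 26. Ring C and the C8–C14 bond still come from the Claisen shift; only the quaternisation is moved.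

**Step 4.** Face discrimination by the catalyst, or the endo preference of an α-methyl dienophile with this acyclic diene, may be insufficient, which would erode the C4/C5 relation or the optical purity. The fallback runs from 6 and 7 back to 8. A Me2AlCl-promoted cycloaddition gives the racemate, that is 8 together with its antipode F8. Condensation with (1R,2R)-N,N′-dimethyl-1,2-diphenylethane-1,2-diamine converts 8 into the imidazolidine F9 and F8 into the diastereomeric imidazolidine F10. These are separated by chromatography, and F9 is hydrolysed on wet silica to return enantiopure 8.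

**Step 18.** The chain may be inefficient, because stannyl radical addition to the neopentyl alkyne is reversible. Plain hydrostannation, 1,5-hydrogen transfer from C11, or homoallyl rearrangement of the C12 radical towards the bicyclo[2.2.2]octane could then compete, and protodestannylation may shift the exocyclic alkene. The fallback runs from 21 to 31. 21 is alkylated with 2,3-dibromopropene instead of 22 to give the 2-bromoallyl lactone F11. The Claisen shift, through the silyl ketene acetal F12 and the trimethylsilyl ester F13, gives the bromoallyl acid F14. The conditions of step 17 take F14 through the hydroxy acid F15 to the bromoallyl spirolactone F16. nBu3SnH and AIBN at higher hydride concentration abstract bromine, so the C16 vinyl radical forms irreversibly and closes onto C13 to give 31 directly, with no tin on carbon.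

## Further compounds

F1 | step 12 | C10,C20 diol from 13 (tertiary hydroxyl on C10) | OC[C@@]1(O)[C@@H](O[Si](C)(C)C(C)(C)C)CC[C@@](C)(CO[Si](C)(C)C(C)(C)C)[C@H]1COCc1ccc(OC)cc1
F2 | step 12 | C20 triethylsilyl ether of F1 | CC[Si](CC)(CC)OC[C@@]1(O)[C@@H](O[Si](C)(C)C(C)(C)C)CC[C@@](C)(CO[Si](C)(C)C(C)(C)C)[C@H]1COCc1ccc(OC)cc1
F3 | step 12 | methyl oxalate of the C10 tertiary alcohol F2 | CC[Si](CC)(CC)OC[C@@]1(OC(=O)C(=O)OC)[C@@H](O[Si](C)(C)C(C)(C)C)CC[C@@](C)(CO[Si](C)(C)C(C)(C)C)[C@H]1COCc1ccc(OC)cc1
F4 | step 12 | cesium oxalate from F3 | CC[Si](CC)(CC)OC[C@@]1(OC(=O)C(=O)[O-])[C@@H](O[Si](C)(C)C(C)(C)C)CC[C@@](C)(CO[Si](C)(C)C(C)(C)C)[C@H]1COCc1ccc(OC)cc1.[Cs+]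
F5 | step 15 | trimethylsilyl ketene acetal of 21 | C=C[C@@H]1C[C@@H]([C@]2(CO[Si](CC)(CC)CC)[C@@H](O[Si](C)(C)C(C)(C)C)CC[C@@](C)(CO[Si](C)(C)C(C)(C)C)[C@H]2COCc3ccc(OC)cc3)C=C(O[Si](C)(C)C)O1
F6 | step 15 | trimethylsilyl ester of F7 | C[Si](C)(C)OC(=O)[C@H]1CC=CC[C@H]1[C@]2(CO[Si](CC)(CC)CC)[C@@H](O[Si](C)(C)C(C)(C)C)CC[C@@](C)(CO[Si](C)(C)C(C)(C)C)[C@H]2COCc3ccc(OC)cc3
F7 | step 15 | ring C cyclohex-3-ene carboxylic acid with hydrogen on C8 | OC(=O)[C@H]1CC=CC[C@H]1[C@]2(CO[Si](CC)(CC)CC)[C@@H](O[Si](C)(C)C(C)(C)C)CC[C@@](C)(CO[Si](C)(C)C(C)(C)C)[C@H]2COCc3ccc(OC)cc3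
F8 | step 4 | antipode of 8 (1S,2R) | C1=C(O[Si](C(C)C)(C(C)C)C(C)C)CC[C@](C)(C=O)[C@@H]1COCc2ccc(OC)cc2
F9 | step 4 | imidazolidine of 8 with the (R,R)-diamine | CN1[C@H](c2ccccc2)[C@@H](c2ccccc2)N(C)C1[C@]1(C)CCC(O[Si](C(C)C)(C(C)C)C(C)C)=C[C@@H]1COCc1ccc(OC)cc1
F10 | step 4 | imidazolidine of F8 with the (R,R)-diamine | CN1[C@H](c2ccccc2)[C@@H](c2ccccc2)N(C)C1[C@@]1(C)CCC(O[Si](C(C)C)(C(C)C)C(C)C)=C[C@H]1COCc1ccc(OC)cc1
F11 | step 18 | 2-bromoallyl analogue of 23 | C=C[C@@H]1C[C@@H]([C@]2(CO[Si](CC)(CC)CC)[C@@H](O[Si](C)(C)C(C)(C)C)CC[C@@](C)(CO[Si](C)(C)C(C)(C)C)[C@H]2COCc3ccc(OC)cc3)[C@H](CC(Br)=C)C(=O)O1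
F12 | step 18 | trimethylsilyl ketene acetal of F11 | C=C[C@@H]1C[C@@H]([C@]2(CO[Si](CC)(CC)CC)[C@@H](O[Si](C)(C)C(C)(C)C)CC[C@@](C)(CO[Si](C)(C)C(C)(C)C)[C@H]2COCc3ccc(OC)cc3)C(CC(Br)=C)=C(O[Si](C)(C)C)O1
F13 | step 18 | trimethylsilyl ester of F14 | C[Si](C)(C)OC(=O)[C@@]1(CC(Br)=C)CC=CC[C@H]1[C@]2(CO[Si](CC)(CC)CC)[C@@H](O[Si](C)(C)C(C)(C)C)CC[C@@](C)(CO[Si](C)(C)C(C)(C)C)[C@H]2COCc3ccc(OC)cc3
F14 | step 18 | 2-bromoallyl analogue of 26 | OC(=O)[C@@]1(CC(Br)=C)CC=CC[C@H]1[C@]2(CO[Si](CC)(CC)CC)[C@@H](O[Si](C)(C)C(C)(C)C)CC[C@@](C)(CO[Si](C)(C)C(C)(C)C)[C@H]2COCc3ccc(OC)cc3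
F15 | step 18 | C20 hydroxy acid from F14 | OC(=O)[C@@]1(CC(Br)=C)CC=CC[C@H]1[C@]2(CO)[C@@H](O[Si](C)(C)C(C)(C)C)CC[C@@](C)(CO[Si](C)(C)C(C)(C)C)[C@H]2COCc3ccc(OC)cc3
F16 | step 18 | 2-bromoallyl analogue of 29 | O=C1[C@@]2(CC(Br)=C)CC=CC[C@H]2[C@]3(CO1)[C@@H](O[Si](C)(C)C(C)(C)C)CC[C@@](C)(CO[Si](C)(C)C(C)(C)C)[C@H]3COCc4ccc(OC)cc4
A1 | alternative 1 | ring A cyclohex-2-enone with the C9 side chain (CH2CO2Me and CH2CH2OSi arms) | O=C1CC[C@@](C)(CO[Si](C)(C)C(C)(C)C)C=C1[C@@H](CC(=O)OC)CCO[Si](C)(C)C(C)(C)C
A2 | alternative 1 | vinylene carbonate | O=C1OC=CO1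
A3 | alternative 1 | cis-fused cyclobutane carbonate photoadduct | O=C1CC[C@@](C)(CO[Si](C)(C)C(C)(C)C)[C@H]2[C@@H]3OC(=O)O[C@@H]3[C@@]12[C@@H](CC(=O)OC)CCO[Si](C)(C)C(C)(C)C
A4 | alternative 2 | α-methylene spirolactone with a 2-(trimethylsilylmethyl)allyl acetate terminus on the C9 chain (acetate carbon unspecified) | C=C1[C@@H](CCC(OC(C)=O)C(=C)C[Si](C)(C)C)[C@]2(COC1=O)[C@@H](OC(C)=O)CC[C@@](C)(COC(C)=O)[C@H]2CO[Si](C)(C)C(C)(C)C
A5 | alternative 2 | 15-deoxo tetracycle, C6 tert-butyldimethylsilyl ether | C=C1C[C@]23C[C@H]1CC[C@H]2[C@]1(COC3=O)[C@@H](OC(C)=O)CC[C@@](C)(COC(C)=O)[C@H]1CO[Si](C)(C)C(C)(C)C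
A6 | alternative 3 | ring A spiro-epoxide, C1 and C19 acetates, C6 tert-butyldimethylsilyl ether | O1C[C@]12[C@@H](OC(C)=O)CC[C@@](C)(COC(C)=O)[C@H]2CO[Si](C)(C)C(C)(C)C
A7 | alternative 3 | 2,2,2-trifluoroethyl acrylate | C=CC(=O)OCC(F)(F)F
A8 | alternative 3 | saturated spirolactone of ring A | O=C1CC[C@]2(CO1)[C@@H](OC(C)=O)CC[C@@](C)(COC(C)=O)[C@H]2CO[Si](C)(C)C(C)(C)C
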